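## Structural features

The target (21) is an achiral depside: two benzoate rings joined by one aryl ester, with no stereocentre and no ring other than the two arenes. Ring A is a 2,4-dimethoxy-6-pentylbenzoyl unit (C1 carries the ester carbonyl C7, C2 and C4 carry OMe, C6 carries pentyl). Ring B is a benzoic acid with the carboxyl on C1', heptyl on C2', the depside oxygen on C4' and OMe on C6'. Each ring has the 1,2,3,5 pattern of an orsellinate-type tetraketide, so C7–C1–C2–C3–C4–C5–C6 of ring A (and the matching atoms of ring B) is a folded poly-β-carbonyl chain; this is the feature the key step exploits. The main difficulty is the depside bond C7(=O)–O–C4': C7 lies between the C2 oxygen and the C6 pentyl chain, so acylating a phenol with the preformed, di-ortho-substituted, electron-rich acid is slow. The second difficulty is that ring B's oxygens are decorated against their natural reactivity: the chelated, less reactive C6' oxygen carries methyl, the more reactive C4' oxygen carries the acyl group, and C1' keeps a free carboxyl. The aryl ester is cleaved by hydroxide or alkoxide, so the acid cannot be freed by saponification, and 2,4-dioxygenated benzoic acids decarboxylate in hot acid. Every phenolic oxygen that is not acylated carries methyl, so a triphenol can be permethylated once the depside bond exists.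

## Logic of the disconnections

21 to 20. The O–CH2Ph bond of a benzyl ester on the C1' carboxyl is added. The acid must be released without hydroxide, and hydrogenolysis does that while leaving the aryl ester alone. The demand is only that nothing else in 20 is reducible, which holds.

20 to 19. The three O–CH3 bonds (on O2, O4 and O6') are cut together. Because all three oxygens end up methylated, no differentiation is needed and 19 is exactly what polyketide folding delivers. The forward step must etherify two chelated hydroxyls without acyl transfer at the depside ester.

19 to 15 and 12 (key). Two bonds are cut: the depside bond C7–O(C4') and the ring A bond C1–C6; the C6 oxygen lost as water is restored. This unfolds ring A into an open chain (18, then 17) and releases it from 12 as acylketene 16, which is masked as 15. In one sentence: ring A and the depside ester are made together when the acylketene from 15 is captured by the free para hydroxyl of 12 and the resulting chain folds by aldol condensation. The gain is that the hindered ester is formed while C7 is still an unhindered ketene carbon, and the ring's substitution pattern is written into the chain. The forward step must select the C4' hydroxyl of 12 over the chelated C6' hydroxyl, and the C1-to-C6 aldol must outrun loss of the aryloxide.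

12 to 7 and 8. The same cut is applied to ring B: the ester C–O bond to 8 and the ring bond C1'–C2', through 11, 10 and 9. Both rings thus come from one type of precursor, and the C4' hydroxyl of 12 is born free and unchelated. The demand is ketene capture by 8 faster than self-condensation of 7.

7 to 3 and 6; 15 to 3 and 14. In each side chain the bond between the terminal methylene and the outer ketone carbon is cut. Both chains then diverge from the one common building block 3, differing only in the acyl donor. The forward step needs the 1,3-dianion of 3 to react at its terminal carbon and stop at the ketone stage.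

3 to 1 and 2. The CH2–C(=O) bond next to the dioxinone is cut, giving two commercial compounds. The demand is γ-selective C-acylation of the dienolate of 1.

6 to 4 and 5; 14 to 13 and 5. The amide C–N bonds are cut, giving commercial acid chlorides and the commercial amine salt.

## Other disconnections considered

Alternative 1: Cut only the depside bond C7(=O)–O(C4') between two finished arenes, acid A1 (2,4-dimethoxy-6-pentylbenzoic acid) and phenol A2 (benzyl 2-heptyl-4-hydroxy-6-methoxybenzoate). The forward key step would acylate A2 with the mixed trifluoroacetic anhydride or the acid chloride of A1 to give 20. This is the plan that comes to mind first. The chosen plan is preferred on three grounds.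
- The carbonyl of A1 is shielded on both sides, so the bond would be made at its most hindered state.
- A2 needs a protect, methylate, deprotect sequence, because its C4' hydroxyl is the more reactive one yet must stay free while the chelated C6' hydroxyl is methylated.
- Each arene needs its own carboxylation, or formylation and oxidation, of a 5-alkylbenzene-1,3-diol, so on paper the route is about a dozen steps with none shared, against nine.

Alternative 2: Cut the two neighbouring ring A bonds C6–pentyl and C1–C7. Bromide A3 (1-bromo-3,5-dimethoxybenzene) would be metalated between Br and OMe and would eliminate to aryne A4 (3,5-dimethoxybenzyne). A pentyl Grignard or cuprate should add at the aryne carbon remote from the flanking methoxy group, so that the aryl anion forms next to the inductively withdrawing C–O bond. Carboxylation of that anion with CO2 would give A1 in one operation. This is short for ring A, but it still ends in the hindered esterification of alternative 1 and leaves the oxygen differentiation of A2 untouched. Ring B could not use the same tactic without an aryne precursor bearing two different oxygens. Alkyl Grignard reagents may also act as bases or hydride donors toward arynes.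

Alternative 3: Cut the ring B bonds C1'–C6', C5'–C6' and C3'–C4' (Danheiser benzannulation). Cyclobutenone A5 (ethyl 2-heptyl-4-oxocyclobut-2-ene-1-carboxylate) would open thermally to a vinylketene and undergo (2+2) addition with siloxyalkyne A6 ((ethynyloxy)tri(propan-2-yl)silane). Four-electron opening, six-electron closure and tautomerisation would give A7 (ethyl 2-heptyl-6-hydroxy-4-{[tri(propan-2-yl)silyl]oxy}benzoate). The ketene oxygen becomes the chelated C6' hydroxyl and the alkyne oxygen the silylated C4' oxygen, so the two are differentiated by construction. The chosen plan is preferred because: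
- A5 has a ring C–H that is both α to the ester and γ to the enone and should isomerise easily;
- A5 and the labile terminal alkyne A6 each need several steps;
- an ester exchange is needed before the end;
- ring A and the hindered ester would still be made as in alternative 1 with A1.

The chosen route makes the differentiation unnecessary by permethylation.

Key step: step 7

Remark: the β-dicarbonyl compounds 3, 7, 10, 11, 15, 17 and 18 are drawn as keto tautomers but will exist largely as enols; 11 and 18 are transient stereoisomer mixtures whose stereocentres vanish on aromatisation.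

## Steps

Step 1
Reactants: 1 2,2,6-trimethyl-4H-1,3-dioxin-4-one; 2 acetyl chloride
Product: 3 2,2-dimethyl-6-(2-oxopropyl)-4H-1,3-dioxin-4-one
Conditions: LiN(SiMe3)2 (2 equiv), THF, −78 °C; then 2, −78 °C; 1 M HCl
Reagents that add atoms: none
Why: γ-Deprotonation of the 6-methyl group gives the lithium dienolate, which is C-acylated at the exocyclic carbon (Claisen-type acylation of a vinylogous ester enolate); the second equivalent of base stores the more acidic product as its enolate and so suppresses double acylation.

Step 2
Reactants: 4 octanoyl chloride; 5 N,O-dimethylhydroxylamine hydrochloride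
Product: 6 N-methoxy-N-methyloctanamide
Conditions: Et3N (2.2 equiv), CH2Cl2, 0 to 23 °C
Reagents that add atoms: none
Why: N-acylation of the liberated hydroxylamine by the acid chloride (Schotten–Baumann-type amide formation) gives the Weinreb amide.

Step 3
Reactants: 3 2,2-dimethyl-6-(2-oxopropyl)-4H-1,3-dioxin-4-one; 6 N-methoxy-N-methyloctanamide
Product: 7 6-(2,4-dioxoundecyl)-2,2-dimethyl-4H-1,3-dioxin-4-one
Conditions: LiN(iPr)2 (2.2 equiv), THF, −78 °C; then 6, −78 to −20 °C; 1 M HCl
Reagents that add atoms: none
Why: Double deprotonation gives the 1,3-dianion of 3, whose terminal, last-formed carbanion attacks the amide; the chelated tetrahedral intermediate survives until the quench, so the new 1,3-diketone is never exposed to carbanion (dianion acylation, Weinreb ketone synthesis).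

Step 4
Reactants: 7 6-(2,4-dioxoundecyl)-2,2-dimethyl-4H-1,3-dioxin-4-one; 8 benzyl alcohol
Product: 12 benzyl 2-heptyl-4,6-dihydroxybenzoate, via acylketene 9 (not isolated), via triketo ester 10 (not isolated), via aldol adduct 11 (not isolated)
Conditions: 8 (1.5 equiv), PhMe, 110 °C; then Cs2CO3, iPrOH/CH2Cl2, 23 °C; then HCl (aq), 23 °C
Reagents that add atoms: none
Why: Retro-[4+2] loss of acetone from the dioxinone gives acylketene 9, which the alcohol traps as triketo ester 10; carbonate then promotes aldol attack of the C1' methylene on the heptyl ketone (ring bond C1'–C2') to give 11, and acid dehydration with enolisation gives the arene (dioxinone thermolysis with ketene trapping, biomimetic aldol aromatisation). The chain fixes every substituent position, and the C4' hydroxyl emerges free and unchelated.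

Step 5
Reactants: 13 hexanoyl chloride; 5 N,O-dimethylhydroxylamine hydrochloride
Product: 14 N-methoxy-N-methylhexanamide
Conditions: Et3N (2.2 equiv), CH2Cl2, 0 to 23 °C
Reagents that add atoms: none
Why: Same amide formation as step 2.

Step 6
Reactants: 3 2,2-dimethyl-6-(2-oxopropyl)-4H-1,3-dioxin-4-one; 14 N-methoxy-N-methylhexanamide
Product: 15 6-(2,4-dioxononyl)-2,2-dimethyl-4H-1,3-dioxin-4-one
Conditions: LiN(iPr)2 (2.2 equiv), THF, −78 °C; then 14, −78 to −20 °C; 1 M HCl
Reagents that add atoms: none
Why: Same terminal acylation of the dianion of 3 as step 3, now with the six-carbon acyl donor.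

Step 7
Reactants: 15 6-(2,4-dioxononyl)-2,2-dimethyl-4H-1,3-dioxin-4-one; 12 benzyl 2-heptyl-4,6-dihydroxybenzoate
Product: 19 benzyl 4-[(2,4-dihydroxy-6-pentylbenzoyl)oxy]-2-heptyl-6-hydroxybenzoate, via acylketene 16 (not isolated), via triketo aryl ester 17 (not isolated), via aldol adduct 18 (not isolated)
Conditions: 12 (1.5 equiv), PhMe, 110 °C; concentrate; Et3N, CH2Cl2, 0 to 23 °C; then HCl (4 M in dioxane), 23 °C
Reagents that add atoms: none
Why: Heating 15 expels acetone by retro-[4+2] to give acylketene 16, whose ketene carbon is the future hindered C7 but is here sp-hybridised and unencumbered; the free C4' hydroxyl of 12 adds across it through the hydrogen-bonded six-centre transition state typical of acylketenes, giving triketo aryl ester 17. The closest known reaction type is dioxinone thermolysis with capture of the acylketene by alcohols or phenols, followed by aldol aromatisation of the 3,5,7-triketo ester, as in step 4. Et3N enolises the C1 methylene of 17, which attacks the C6 ketone in a 6-(enolendo)-exo-trig aldol closure to 18 (ring bond C1–C6); acid then removes water and the two remaining ketones enolise, and aromatisation makes the sequence irreversible. No stereocentre persists, since the two in 18 are erased. The first selectivity needed is the choice of hydroxyl in 12: the C4' hydroxyl is free, more acidic and unhindered, whereas the C6' hydroxyl is locked in a hydrogen bond to the benzyl ester carbonyl and flanked by it, and the excess of 12 disfavours double acylation. The second is the folding mode: C1-to-C6 aldol must beat lactonisation through the C4 enol oxygen and C5-to-C7 Claisen closure, both of which expel the aryloxide. This is favoured by a weak amine base in an aprotic medium with no outside nucleophile, so that any E1cB return to 16 is simply recaptured by the same phenoxide, and by the irreversible dehydration of 18. The substitution pattern needs no control, because the carboxyl, the two oxygens and the pentyl group are fixed by the chain.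

Step 8
Reactants: 19 benzyl 4-[(2,4-dihydroxy-6-pentylbenzoyl)oxy]-2-heptyl-6-hydroxybenzoate
Product: 20 benzyl 4-[(2,4-dimethoxy-6-pentylbenzoyl)oxy]-2-heptyl-6-methoxybenzoate
Conditions: MeI (excess), K2CO3, acetone (dry), 56 °C
Reagents that add atoms: iodomethane, CI
Why: Williamson etherification of all three phenols; the free C4 hydroxyl reacts first and the two chelated hydroxyls follow on heating, while the depside carbonyl, flanked by the C2 oxygen and the C6 pentyl chain, is shielded from phenoxide or carbonate in the dry medium.

Step 9
Reactants: 20 benzyl 4-[(2,4-dimethoxy-6-pentylbenzoyl)oxy]-2-heptyl-6-methoxybenzoate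
Product: 21 4-[(2,4-dimethoxy-6-pentylbenzoyl)oxy]-2-heptyl-6-methoxybenzoic acid
Conditions: H2 (1 atm), Pd/C (10 wt% Pd), EtOAc, 23 °C
Reagents that add atoms: none
Why: Hydrogenolysis of the benzylic C–O bond on palladium metal frees the acid under neutral conditions; the aryl ester, the methyl ethers and both arenes are inert, and no hydroxide or hot acid is used, so neither depside cleavage nor decarboxylation is expected.

## Compound list

1 | 2,2,6-trimethyl-4H-1,3-dioxin-4-one | CC1=CC(=O)OC(C)(C)O1 | starting material
2 | acetyl chloride | CC(=O)Cl | starting material
3 | 2,2-dimethyl-6-(2-oxopropyl)-4H-1,3-dioxin-4-one | CC(=O)CC1=CC(=O)OC(C)(C)O1 | intermediate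
4 | octanoyl chloride | CCCCCCCC(=O)Cl | starting material
5 | N,O-dimethylhydroxylamine hydrochloride | CNOC.Cl | starting material
6 | N-methoxy-N-methyloctanamide | CCCCCCCC(=O)N(C)OC | intermediate
7 | 6-(2,4-dioxoundecyl)-2,2-dimethyl-4H-1,3-dioxin-4-one | CCCCCCCC(=O)CC(=O)CC1=CC(=O)OC(C)(C)O1 | intermediate
8 | benzyl alcohol | OCc1ccccc1 | starting material
9 | 3,5,7-trioxotetradec-1-en-1-one (acylketene; not isolated) | O=C=CC(=O)CC(=O)CC(=O)CCCCCCC | intermediate
10 | benzyl 3,5,7-trioxotetradecanoate (triketo ester; not isolated) | CCCCCCCC(=O)CC(=O)CC(=O)CC(=O)OCc1ccccc1 | intermediate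
11 | benzyl 2-heptyl-2-hydroxy-4,6-dioxocyclohexane-1-carboxylate (aldol adduct, stereoisomer mixture; not isolated) | CCCCCCCC1(O)CC(=O)CC(=O)C1C(=O)OCc1ccccc1 | intermediate
12 | benzyl 2-heptyl-4,6-dihydroxybenzoate | CCCCCCCc1cc(O)cc(O)c1C(=O)OCc1ccccc1 | intermediate
13 | hexanoyl chloride | CCCCCC(=O)Cl | starting material
14 | N-methoxy-N-methylhexanamide | CCCCCC(=O)N(C)OC | intermediate
15 | 6-(2,4-dioxononyl)-2,2-dimethyl-4H-1,3-dioxin-4-one | CCCCCC(=O)CC(=O)CC1=CC(=O)OC(C)(C)O1 | intermediate
16 | 3,5,7-trioxododec-1-en-1-one (acylketene; not isolated) | O=C=CC(=O)CC(=O)CC(=O)CCCCC | intermediate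
17 | benzyl 2-heptyl-6-hydroxy-4-[(3,5,7-trioxododecanoyl)oxy]benzoate (triketo aryl ester; not isolated) | CCCCCC(=O)CC(=O)CC(=O)CC(=O)Oc1cc(CCCCCCC)c(C(=O)OCc2ccccc2)c(O)c1 | intermediate
18 | benzyl 2-heptyl-6-hydroxy-4-[(2-hydroxy-4,6-dioxo-2-pentylcyclohexane-1-carbonyl)oxy]benzoate (aldol adduct, stereoisomer mixture; not isolated) | CCCCCC1(O)CC(=O)CC(=O)C1C(=O)Oc1cc(CCCCCCC)c(C(=O)OCc2ccccc2)c(O)c1 | intermediate
19 | benzyl 4-[(2,4-dihydroxy-6-pentylbenzoyl)oxy]-2-heptyl-6-hydroxybenzoate | CCCCCc1cc(O)cc(O)c1C(=O)Oc1cc(CCCCCCC)c(C(=O)OCc2ccccc2)c(O)c1 | intermediate
20 | benzyl 4-[(2,4-dimethoxy-6-pentylbenzoyl)oxy]-2-heptyl-6-methoxybenzoate | CCCCCc1cc(OC)cc(OC)c1C(=O)Oc1cc(CCCCCCC)c(C(=O)OCc2ccccc2)c(OC)c1 | intermediate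
21 | 4-[(2,4-dimethoxy-6-pentylbenzoyl)oxy]-2-heptyl-6-methoxybenzoic acid | CCCCCCCc1cc(OC(=O)c2c(CCCCC)cc(OC)cc2OC)cc(OC)c1C(=O)O | target

## Step count and risks

Total step count: 9. Longest linear sequence: 6 (steps 1, 3, 4, 7, 8, 9).

Step 7 (key). Three processes may divert it. Ketene 16 may be captured by its own enol oxygen (pyrone formation) before the weakly nucleophilic phenol adds. After trapping, the activated aryl ester of 17 may expel the aryloxide (lactonisation or Claisen closure) instead of undergoing the aldol. Some acylation may occur at the chelated hydroxyl. Fallback, setting out from 15 and returning at 20: the ring is formed before the ester. Treating 15 with Et3N in CH2Cl2 should let the dioxinone carbon act as the aldol donor and give 7-hydroxy-2,2-dimethyl-5-pentyl-4H-1,3-benzodioxin-4-one F1. Methylation (MeI, K2CO3) would give 7-methoxy-2,2-dimethyl-5-pentyl-4H-1,3-benzodioxin-4-one F2. Acyl transfer from F2 to the C4' phenoxide of 12 (Cs2CO3 or NaH, THF/DMF), with loss of acetone, would give benzyl 2-heptyl-6-hydroxy-4-[(2-hydroxy-4-methoxy-6-pentylbenzoyl)oxy]benzoate F3. Methylation of F3 under the step 8 conditions gives 20.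

Step 4. Self-condensation of 7 to the benzodioxinone may precede ketene release, and dehydration of 11 may be incomplete. Fallback, from 7 back to 12: let the self-condensation run on purpose (Et3N, CH2Cl2) to 5-heptyl-7-hydroxy-2,2-dimethyl-4H-1,3-benzodioxin-4-one F6, then open the acetonide with sodium benzyloxide (8, NaH, THF) to give 12 and acetone.

Step 3. Proton transfer from the α-methylene of 6 to the dianion, O-acylation, or cyclisation of the diketone on work-up may lower the return. Fallback, from 3 back to 7: aldol addition of the same dianion to octanal gives racemic 6-(4-hydroxy-2-oxoundecyl)-2,2-dimethyl-4H-1,3-dioxin-4-one F4, and Dess–Martin periodinane oxidation of the β-hydroxy ketone gives 7.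

Step 6. The same processes as in step 3 apply. Fallback, from 3 back to 15: dianion aldol with hexanal to racemic 6-(4-hydroxy-2-oxononyl)-2,2-dimethyl-4H-1,3-dioxin-4-one F5, then Dess–Martin oxidation to 15.

Step 8. Etherification of the two chelated hydroxyls may stall, and prolonged heating with carbonate may cause acyl transfer at the depside ester. Fallback, from 19 directly to 20: Mitsunobu etherification (MeOH, PPh3, diisopropyl azodicarboxylate, THF), which activates methanol and uses the phenols as neutral pronucleophiles, so no phenoxide or carbonate is present.

## Further compounds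

F1 | step 7 | 7-hydroxy-2,2-dimethyl-5-pentyl-4H-1,3-benzodioxin-4-one | CCCCCc1cc(O)cc2OC(C)(C)OC(=O)c12
F2 | step 7 | 7-methoxy-2,2-dimethyl-5-pentyl-4H-1,3-benzodioxin-4-one | CCCCCc1cc(OC)cc2OC(C)(C)OC(=O)c12
F3 | step 7 | benzyl 2-heptyl-6-hydroxy-4-[(2-hydroxy-4-methoxy-6-pentylbenzoyl)oxy]benzoate | CCCCCc1cc(OC)cc(O)c1C(=O)Oc1cc(CCCCCCC)c(C(=O)OCc2ccccc2)c(O)c1
F6 | step 4 | 5-heptyl-7-hydroxy-2,2-dimethyl-4H-1,3-benzodioxin-4-one | CCCCCCCc1cc(O)cc2OC(C)(C)OC(=O)c12
F4 | step 3 | 6-(4-hydroxy-2-oxoundecyl)-2,2-dimethyl-4H-1,3-dioxin-4-one (racemic) | CCCCCCCC(O)CC(=O)CC1=CC(=O)OC(C)(C)O1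
F5 | step 6 | 6-(4-hydroxy-2-oxononyl)-2,2-dimethyl-4H-1,3-dioxin-4-one (racemic) | CCCCCC(O)CC(=O)CC1=CC(=O)OC(C)(C)O1
F0 | step 8 | none | none
A1 | alternative 1 | 2,4-dimethoxy-6-pentylbenzoic acid | CCCCCc1cc(OC)cc(OC)c1C(=O)O
A2 | alternative 1 | benzyl 2-heptyl-4-hydroxy-6-methoxybenzoate | CCCCCCCc1cc(O)cc(OC)c1C(=O)OCc1ccccc1
A3 | alternative 2 | 1-bromo-3,5-dimethoxybenzene | COc1cc(Br)cc(OC)c1
A4 | alternative 2 | 3,5-dimethoxybenzyne (1,2-didehydro-3,5-dimethoxybenzene) | COC1=CC(OC)=CC#C1
A5 | alternative 3 | ethyl 2-heptyl-4-oxocyclobut-2-ene-1-carboxylate (racemic) | CCCCCCCC1=CC(=O)C1C(=O)OCC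
A6 | alternative 3 | (ethynyloxy)tri(propan-2-yl)silane | C#CO[Si](C(C)C)(C(C)C)C(C)C
A7 | alternative 3 | ethyl 2-heptyl-6-hydroxy-4-{[tri(propan-2-yl)silyl]oxy}benzoate | CCCCCCCc1cc(O[Si](C(C)C)(C(C)C)C(C)C)cc(O)c1C(=O)OCC
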